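**Retrosynthetic overview**
1. Target 29 ← desilylation ← SeO2 hydroxylation of the C10 methyl (ene/[2,3]; turns C1=C10 from ring-trans to ring-cis) ← angeloylation of 8-OH ← hydroxy α-methylene lactone 24.
2. 24 ← Mannich methylenation ← trans-fused lactone 21 ← 8-OH-directed anti reduction and lactonisation ← keto ester 18.
3. 18 (ten-membered ring, C7 and C8) ← anionic oxy-Cope [3,3] ring expansion of the trans-1,2-dialkenylcyclohexanol 14 with in-situ enolate alkylation (key step, forms C8–C9).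
4. 14 ← ketone 7 + (Z)-PMBOCH=CHLi; 7 ← (R)-cyclohex-3-ene-1-carboxylic acid 1 (the only purchased stereocentre, C4) by iodolactonisation and Ni-catalysed isopropenylation.
5. Ring order: cyclohexane (bought) → ten-membered carbocycle (oxy-Cope) → γ-lactone.

Assumption: resolved (R)-cyclohex-3-ene-1-carboxylic acid is taken as the cheap chiral starting material; ten-membered compounds carry germacrane numbering (C1=C10 with C14 on C10, C15 on C4, lactone O on C6, C11–C13 on C7, acyloxy on C8), and because the CIP label of C1=C10 is E throughout, "ring-trans"/"ring-cis" (C2 anti/syn to C9) is stated as well.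

**Route**

Step 1
Reactants: 1 (R)-cyclohex-3-ene-1-carboxylic acid
Product: 2 (1R,4R,5R)-4-iodo-6-oxabicyclo[3.2.1]octan-7-one
Conditions: I2, KI, NaHCO3, H2O, 0 °C → rt, dark
Reagents that add atoms: iodine, II
Why: Iodolactonisation; the carboxylate opens the iodonium anti, which puts O on the ring carbon 1,3 to the side chain and I on the carbon 1,4 to it (trans to O), so the later ketone and isopropenyl positions are fixed by the purchased stereocentre.

Step 2
Reactants: 2 iodolactone + 3 2-bromopropene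
Product: 4 (1R,4S,5R)-4-(prop-1-en-2-yl)-6-oxabicyclo[3.2.1]octan-7-one
Conditions: 3 (3 equiv), NiBr2·glyme (10 mol%), 4,4′-di-tert-butyl-2,2′-bipyridine (10 mol%), Mn powder (2 equiv), DMA, 25 °C
Reagents that add atoms: none
Why: Ni-catalysed reductive cross-electrophile coupling of a secondary alkyl iodide with an alkenyl bromide; the C4 radical is captured on the exo face anti to the axial lactone C–O bond, so isopropenyl replaces iodine with retention (trans to O), and Mn is used instead of Zn to limit reductive opening of the iodolactone.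

Step 3
Reactants: 4 isopropenyl lactone
Product: 5 (1R,2S,5R)-5-(hydroxymethyl)-2-(prop-1-en-2-yl)cyclohexan-1-ol
Conditions: LiAlH4, THF, 0 °C → rt; H2O work-up
Reagents that add atoms: none
Why: Hydride reduction of the lactone leaves all stereocentres untouched and gives the all-equatorial diol (a 7-hydroxy-isopulegol).

Step 4
Reactants: 5 diol
Product: 6 (1R,2S,5R)-5-{[tert-butyl(diphenyl)silyl]oxymethyl}-2-(prop-1-en-2-yl)cyclohexan-1-ol
Conditions: TBDPSCl (1.05 equiv), imidazole, CH2Cl2, 0 °C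
Reagents that add atoms: tert-butyl(chloro)diphenylsilane, CC(C)(C)[Si](Cl)(c1ccccc1)c1ccccc1
Why: Selective silylation of the primary alcohol by the bulky chlorosilane.

Step 5
Reactants: 6 mono-silyl ether
Product: 7 (2S,5R)-5-{[tert-butyl(diphenyl)silyl]oxymethyl}-2-(prop-1-en-2-yl)cyclohexan-1-one
Conditions: Dess–Martin periodinane, NaHCO3, CH2Cl2, 0 °C → rt
Reagents that add atoms: none
Why: Buffered Dess–Martin oxidation gives the ketone without epimerising the α-centre (isopropenyl stays trans to CH2OSi, both equatorial) or conjugating the alkene.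

Step 6
Reactants: 8 4-methoxybenzyl alcohol + 9 ethyl vinyl ether
Product: 10 4-methoxybenzyl vinyl ether
Conditions: 9 (solvent), Pd(OAc)2 (2 mol%), 1,10-phenanthroline (2 mol%), rt
Reagents that add atoms: none
Why: Pd(II)-catalysed transfer vinylation (transetherification) driven by excess ethyl vinyl ether.

Step 7
Reactants: 10 4-methoxybenzyl vinyl ether
Product: 12 (Z)-1-bromo-2-[(4-methoxybenzyl)oxy]ethene, via dibromo ether 11 (not isolated)
Conditions: Br2 (1.0 equiv), CH2Cl2, −78 °C; then i-Pr2NEt, −78 → 40 °C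
Reagents that add atoms: bromine, BrBr
Why: Bromine addition to the enol ether then dehydrobromination of the α,β-dibromo ether, which gives the cis (Z) β-bromo enol ether as for the ethyl analogue.

Step 8
Reactants: 12 (Z)-bromo enol ether + 7 ketone
Product: 14 (1S,2S,5R)-5-{[tert-butyl(diphenyl)silyl]oxymethyl}-1-{(Z)-2-[(4-methoxybenzyl)oxy]ethenyl}-2-(prop-1-en-2-yl)cyclohexan-1-ol, via alkenyllithium 13 (not isolated)
Conditions: 12, t-BuLi (2.0 equiv), Et2O, −78 °C; then 7, −78 °C; H2O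
Reagents that add atoms: none
Why: Br–Li exchange with retention of the Z geometry, then 1,2-addition from the equatorial direction trans to the α-isopropenyl group, so both alkenyl groups are equatorial and OH is axial (carbinol centre set by the substrate).

Step 9
Reactants: 14 dialkenyl carbinol + 15 methyl bromoacetate
Product: 18 methyl (4R,7R,8R,1(10)E)-8-[(4-methoxybenzyl)oxy]-6-oxo-15-[(tert-butyldiphenylsilyl)oxy]-13-norgermacr-1(10)-en-12-oate (ring-trans alkene), via potassium alkoxide 16 (not isolated), via potassium enolate 17 (not isolated)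
Conditions: KHMDS (1.1 equiv), THF, 0 → 40 °C (no crown ether); then 15, −78 → −40 °C
Reagents that add atoms: none
Why: Anionic oxy-Cope [3,3]-sigmatropic ring expansion through the chair transition state with both ring bonds equatorial (ring-trans C1=C10 and ring-trans enolate), in which the Z enol-ether oxygen sits axial and K-bridged to the alkoxide and so sets C8; the chelated enolate holds C8–O near its nodal plane (no β-elimination) and is alkylated Fráter–Seebach-like on the peripheral face anti to C8–C9, which sets C7.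

Step 10
Reactants: 18 keto ester
Product: 19 methyl (4R,7R,8R,1(10)E)-8-hydroxy-6-oxo-15-[(tert-butyldiphenylsilyl)oxy]-13-norgermacr-1(10)-en-12-oate
Conditions: DDQ, CH2Cl2/pH 7 buffer, 0 °C
Reagents that add atoms: none
Why: Oxidative PMB-ether cleavage under neutral conditions frees 8-OH without base, so the β-hydroxy ketone and the C7 centre survive.

Step 11
Reactants: 19 β-hydroxy ketone
Product: 21 (4R,6R,7R,8R,1(10)E)-8-hydroxy-15-[(tert-butyldiphenylsilyl)oxy]-13-norgermacr-1(10)-en-12,6-olide (trans-fused), via diol ester 20 (not isolated)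
Conditions: Me4NBH(OAc)3, MeCN/AcOH (1:1), −30 °C; then PPTS (cat.), PhMe, 50 °C
Reagents that add atoms: none
Why: Evans–Saksena reduction delivers hydride intramolecularly from the 8-O-bound borohydride and gives the 1,3-anti diol (6R); the 6-OH then closes the trans-fused γ-lactone, the 8β-OH being able to form only the more strained cis-fused isomer, which the acid equilibrates.

Step 12
Reactants: 21 hydroxy lactone
Product: 24 (4R,6R,7R,8R,1(10)E)-8-hydroxy-15-[(tert-butyldiphenylsilyl)oxy]germacra-1(10),11(13)-dien-12,6-olide (ring-trans), via Mannich base 22 (not isolated), via ammonium iodide 23 (not isolated)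
Conditions: LDA (2.5 equiv), THF, −78 °C; Me2N+=CH2 I−, −78 → 0 °C; H2O; then MeI, MeOH, rt; then aq NaHCO3, rt
Reagents that add atoms: N,N-dimethylmethyleneiminium iodide (Eschenmoser's salt), C=[N+](C)C.[I-]
Why: Mannich reaction of the lactone enolate (alkoxide/enolate dianion) then quaternisation and β-elimination gives the α-methylene lactone without touching any stereocentre.

Step 13
Reactants: 24 hydroxy α-methylene lactone + 25 angelic acid
Product: 27 (4R,6R,7S,8R,1(10)E)-8-(angeloyloxy)-15-[(tert-butyldiphenylsilyl)oxy]germacra-1(10),11(13)-dien-12,6-olide (ring-trans), via mixed anhydride 26 (not isolated)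
Conditions: 25, 2,4,6-Cl3C6H2COCl, Et3N, PhMe, rt; then 24, 80 °C
Reagents that add atoms: none
Why: Yamaguchi-type mixed-anhydride esterification run without DMAP, which acylates the 8-OH with retention and avoids angelate → tiglate isomerisation.

Step 14
Reactants: 27 angelate
Product: 28 (4R,6R,7S,8R,1(10)E)-8-(angeloyloxy)-14-hydroxy-15-[(tert-butyldiphenylsilyl)oxy]germacra-1(10),11(13)-dien-12,6-olide (ring-cis)
Conditions: SeO2 (20 mol%), t-BuOOH (3 equiv), CH2Cl2, rt
Reagents that add atoms: tert-butyl hydroperoxide, CC(C)(C)OO (oxygen source; selenium dioxide, O=[Se]=O, is the catalytic carrier)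
Why: SeO2 allylic oxidation (ene reaction then [2,3]-sigmatropic shift) at the methyl of the only electron-rich alkene; the [2,3] step places CH2OH cis to H-1, which converts the ring-trans into the ring-cis double bond as in parthenolide → melampomagnolide B.

Step 15
Reactants: 28 silyl ether
Product: 29 (4R,6R,7S,8R,1(10)E)-8-(angeloyloxy)-14,15-dihydroxygermacra-1(10),11(13)-dien-12,6-olide (ring-cis; target)
Conditions: HF·pyridine, pyridine/THF, 0 °C → rt
Reagents that add atoms: none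
Why: Fluoride-mediated desilylation; the buffered HF leaves the angelate, allylic alcohol and α-methylene lactone intact.

**Compound list**
1 | (R)-cyclohex-3-ene-1-carboxylic acid | OC(=O)[C@H]1CC=CCC1 | starting material
2 | (1R,4R,5R)-4-iodo-6-oxabicyclo[3.2.1]octan-7-one | O=C1O[C@@H]2C[C@H]1CC[C@H]2I | intermediate
3 | 2-bromopropene | CC(Br)=C | starting material
4 | (1R,4S,5R)-4-(prop-1-en-2-yl)-6-oxabicyclo[3.2.1]octan-7-one | O=C1O[C@@H]2C[C@H]1CC[C@H]2C(C)=C | intermediate
5 | (1R,2S,5R)-5-(hydroxymethyl)-2-(prop-1-en-2-yl)cyclohexan-1-ol | OC[C@@H]1CC[C@@H](C(C)=C)[C@H](O)C1 | intermediate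
6 | (1R,2S,5R)-5-{[tert-butyl(diphenyl)silyl]oxymethyl}-2-(prop-1-en-2-yl)cyclohexan-1-ol | CC(C)(C)[Si](OC[C@@H]1CC[C@@H](C(C)=C)[C@H](O)C1)(c1ccccc1)c1ccccc1 | intermediate
7 | (2S,5R)-5-{[tert-butyl(diphenyl)silyl]oxymethyl}-2-(prop-1-en-2-yl)cyclohexan-1-one | CC(C)(C)[Si](OC[C@@H]1CC[C@@H](C(C)=C)C(=O)C1)(c1ccccc1)c1ccccc1 | intermediate
8 | 4-methoxybenzyl alcohol | COc1ccc(CO)cc1 | starting material
9 | ethyl vinyl ether | C=COCC | starting material
10 | 4-methoxybenzyl vinyl ether | C=COCc1ccc(OC)cc1 | intermediate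
11 | 1-[(1,2-dibromoethoxy)methyl]-4-methoxybenzene | BrCC(Br)OCc1ccc(OC)cc1 | intermediate (not isolated)
12 | (Z)-1-bromo-2-[(4-methoxybenzyl)oxy]ethene | Br/C=C\OCc1ccc(OC)cc1 | intermediate
13 | (Z)-2-[(4-methoxybenzyl)oxy]ethenyllithium | [Li]/C=C\OCc1ccc(OC)cc1 | intermediate (not isolated)
14 | (1S,2S,5R)-5-{[tert-butyl(diphenyl)silyl]oxymethyl}-1-{(Z)-2-[(4-methoxybenzyl)oxy]ethenyl}-2-(prop-1-en-2-yl)cyclohexan-1-ol | CC(C)(C)[Si](OC[C@@H]1CC[C@@H](C(C)=C)[C@](O)(/C=C\OCc2ccc(OC)cc2)C1)(c1ccccc1)c1ccccc1 | intermediate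
15 | methyl bromoacetate | COC(=O)CBr | starting material
16 | potassium alkoxide of 14 | CC(C)(C)[Si](OC[C@@H]1CC[C@@H](C(C)=C)[C@]([O-])(/C=C\OCc2ccc(OC)cc2)C1)(c1ccccc1)c1ccccc1.[K+] | intermediate (not isolated)
17 | potassium (4R,8R,6Z,1(10)E)-8-[(4-methoxybenzyl)oxy]-15-[(tert-butyldiphenylsilyl)oxy]-11,12,13-trinorgermacra-1(10),6-dien-6-olate (both ring double bonds ring-trans) | [K+].[O-]/C1=C\[C@H](OCc2ccc(OC)cc2)C/C(C)=C/CC[C@@H](CO[Si](c2ccccc2)(c2ccccc2)C(C)(C)C)C1 | intermediate (not isolated)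
18 | methyl (4R,7R,8R,1(10)E)-8-[(4-methoxybenzyl)oxy]-6-oxo-15-[(tert-butyldiphenylsilyl)oxy]-13-norgermacr-1(10)-en-12-oate (ring-trans) | O=C1[C@H](CC(=O)OC)[C@H](OCc2ccc(OC)cc2)C/C(C)=C/CC[C@@H](CO[Si](c2ccccc2)(c2ccccc2)C(C)(C)C)C1 | intermediate
19 | methyl (4R,7R,8R,1(10)E)-8-hydroxy-6-oxo-15-[(tert-butyldiphenylsilyl)oxy]-13-norgermacr-1(10)-en-12-oate | O=C1[C@H](CC(=O)OC)[C@H](O)C/C(C)=C/CC[C@@H](CO[Si](c2ccccc2)(c2ccccc2)C(C)(C)C)C1 | intermediate
20 | methyl (4R,6R,7S,8R,1(10)E)-6,8-dihydroxy-15-[(tert-butyldiphenylsilyl)oxy]-13-norgermacr-1(10)-en-12-oate | O[C@H]1[C@H](CC(=O)OC)[C@H](O)C/C(C)=C/CC[C@@H](CO[Si](c2ccccc2)(c2ccccc2)C(C)(C)C)C1 | intermediate (not isolated)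
21 | (4R,6R,7R,8R,1(10)E)-8-hydroxy-15-[(tert-butyldiphenylsilyl)oxy]-13-norgermacr-1(10)-en-12,6-olide (trans-fused) | O=C1O[C@@H]2C[C@H](CO[Si](c3ccccc3)(c3ccccc3)C(C)(C)C)CC/C=C(\C)C[C@@H](O)[C@H]2C1 | intermediate
22 | (4R,6R,7R,8R)-13-(dimethylamino)-8-hydroxy-15-[(tert-butyldiphenylsilyl)oxy]germacr-1(10)-en-12,6-olide (C11 epimers) | O=C1O[C@@H]2C[C@H](CO[Si](c3ccccc3)(c3ccccc3)C(C)(C)C)CC/C=C(\C)C[C@@H](O)[C@H]2C1CN(C)C | intermediate (not isolated)
23 | N-methyl ammonium iodide of 22 | O=C1O[C@@H]2C[C@H](CO[Si](c3ccccc3)(c3ccccc3)C(C)(C)C)CC/C=C(\C)C[C@@H](O)[C@H]2C1C[N+](C)(C)C.[I-] | intermediate (not isolated)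
24 | (4R,6R,7R,8R,1(10)E)-8-hydroxy-15-[(tert-butyldiphenylsilyl)oxy]germacra-1(10),11(13)-dien-12,6-olide (ring-trans) | C=C1C(=O)O[C@@H]2C[C@H](CO[Si](c3ccccc3)(c3ccccc3)C(C)(C)C)CC/C=C(\C)C[C@@H](O)[C@@H]12 | intermediate
25 | angelic acid, (Z)-2-methylbut-2-enoic acid | C/C=C(/C)C(=O)O | starting material
26 | angelic 2,4,6-trichlorobenzoic anhydride | C/C=C(/C)C(=O)OC(=O)c1c(Cl)cc(Cl)cc1Cl | intermediate (not isolated)
27 | (4R,6R,7S,8R,1(10)E)-8-(angeloyloxy)-15-[(tert-butyldiphenylsilyl)oxy]germacra-1(10),11(13)-dien-12,6-olide (ring-trans) | C=C1C(=O)O[C@@H]2C[C@H](CO[Si](c3ccccc3)(c3ccccc3)C(C)(C)C)CC/C=C(\C)C[C@@H](OC(=O)/C(C)=C\C)[C@@H]12 | intermediate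
28 | (4R,6R,7S,8R,1(10)E)-8-(angeloyloxy)-14-hydroxy-15-[(tert-butyldiphenylsilyl)oxy]germacra-1(10),11(13)-dien-12,6-olide (ring-cis) | C=C1C(=O)O[C@@H]2C[C@H](CO[Si](c3ccccc3)(c3ccccc3)C(C)(C)C)CC/C=C(/CO)C[C@@H](OC(=O)/C(C)=C\C)[C@@H]12 | intermediate
29 | (4R,6R,7S,8R,1(10)E)-8-(angeloyloxy)-14,15-dihydroxygermacra-1(10),11(13)-dien-12,6-olide (ring-cis) | C=C1C(=O)O[C@@H]2C[C@H](CO)CC/C=C(/CO)C[C@@H](OC(=O)/C(C)=C\C)[C@@H]12 | target

**Step count**
Total: 15 steps. Longest linear sequence: 13 steps (1 → 29 through steps 1–5 and 8–15); the side branch is steps 6–7.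

**Three steps most likely to fail**

Step 2 (Ni/Mn coupling on the iodolactone). The β-acyloxy alkyl iodide may be reduced back to 1 (loss of carboxylate), or the isopropenyl group may enter cis to the lactone oxygen. The fallback sets out from 1 and comes back at 7. LiAlH4 reduces 1 to (R)-cyclohex-3-en-1-ylmethanol F1, which is silylated to tert-butyl{[(1R)-cyclohex-3-en-1-yl]methoxy}diphenylsilane F2. mCPBA gives a roughly 1:1 epoxide mixture, from which the epoxide trans to the side chain, tert-butyl{[(1S,3R,6R)-7-oxabicyclo[4.1.0]heptan-3-yl]methoxy}diphenylsilane F3, is separated. Isopropenylmagnesium bromide with CuI opens F3 trans-diaxially (Fürst–Plattner) at the ring carbon para to the side chain to give (1S,2R,5R)-5-{[tert-butyl(diphenyl)silyl]oxymethyl}-2-(prop-1-en-2-yl)cyclohexan-1-ol F4. Dess–Martin oxidation gives the cis ketone (2R,5R)-5-{[tert-butyl(diphenyl)silyl]oxymethyl}-2-(prop-1-en-2-yl)cyclohexan-1-one F5, and DBU equilibration converts it to the trans ketone 7 (the cis isomer is recycled).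

Step 9 (oxy-Cope with in-situ alkylation). The axial Z-alkoxy group may slow the chair pathway, and the warm potassium enolate may lose the 8-alkoxide or alkylate poorly. The fallback sets out from 14 and comes back at 18. The rearrangement is run with KHMDS as before but quenched at −78 °C with Me3SiCl as soon as 14 is consumed, and the trimethylsilyl enol ether of the ring-expanded ketone F6 is isolated. F6 is then converted with MeLi (THF, −78 °C) into the tighter, chelated lithium enolate, which is alkylated with 15 and HMPA at −78 °C to give 18.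

Step 11 (directed reduction and lactonisation). The 8-OH may lactonise onto the ester before or after reduction, or hydride delivery may be unselective in the ten-membered ring. The fallback sets out from 18 (PMB still on O8) and comes back at 21. L-Selectride attacks the ketone under Felkin/peripheral control to give the 6-epi alkoxide, which closes to the cis-fused (4R,6S,7R,8R)-8-[(4-methoxybenzyl)oxy] lactone F7. LiOH opens it to the (4R,6S,7S,8R)-6-hydroxy acid F8. Mitsunobu lactonisation (PPh3, DIAD) closes the ring with inversion at C6 to the trans-fused (4R,6R,7R,8R)-8-[(4-methoxybenzyl)oxy] lactone F9, and DDQ then removes the PMB group to give 21.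

**Further compounds**
F1 | step 2 | (R)-cyclohex-3-en-1-ylmethanol | OC[C@H]1CC=CCC1
F2 | step 2 | tert-butyl{[(1R)-cyclohex-3-en-1-yl]methoxy}diphenylsilane | CC(C)(C)[Si](OC[C@H]1CC=CCC1)(c1ccccc1)c1ccccc1
F3 | step 2 | tert-butyl{[(1S,3R,6R)-7-oxabicyclo[4.1.0]heptan-3-yl]methoxy}diphenylsilane (epoxide trans to the side chain) | CC(C)(C)[Si](OC[C@H]1C[C@@H]2O[C@@H]2CC1)(c1ccccc1)c1ccccc1
F4 | step 2 | (1S,2R,5R)-5-{[tert-butyl(diphenyl)silyl]oxymethyl}-2-(prop-1-en-2-yl)cyclohexan-1-ol | CC(C)(C)[Si](OC[C@@H]1CC[C@H](C(C)=C)[C@@H](O)C1)(c1ccccc1)c1ccccc1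
F5 | step 2 | (2R,5R)-5-{[tert-butyl(diphenyl)silyl]oxymethyl}-2-(prop-1-en-2-yl)cyclohexan-1-one | CC(C)(C)[Si](OC[C@@H]1CC[C@H](C(C)=C)C(=O)C1)(c1ccccc1)c1ccccc1
F6 | step 9 | (4R,8R,6Z,1(10)E)-8-[(4-methoxybenzyl)oxy]-15-[(tert-butyldiphenylsilyl)oxy]-6-(trimethylsilyloxy)-11,12,13-trinorgermacra-1(10),6-diene | C[Si](C)(C)O/C1=C\[C@H](OCc2ccc(OC)cc2)C/C(C)=C/CC[C@@H](CO[Si](c2ccccc2)(c2ccccc2)C(C)(C)C)C1
F7 | step 11 | (4R,6S,7R,8R,1(10)E)-8-[(4-methoxybenzyl)oxy]-15-[(tert-butyldiphenylsilyl)oxy]-13-norgermacr-1(10)-en-12,6-olide (cis-fused) | O=C1O[C@H]2C[C@H](CO[Si](c3ccccc3)(c3ccccc3)C(C)(C)C)CC/C=C(\C)C[C@@H](OCc3ccc(OC)cc3)[C@H]2C1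
F8 | step 11 | (4R,6S,7S,8R,1(10)E)-6-hydroxy-8-[(4-methoxybenzyl)oxy]-15-[(tert-butyldiphenylsilyl)oxy]-13-norgermacr-1(10)-en-12-oic acid | O[C@@H]1[C@H](CC(=O)O)[C@H](OCc2ccc(OC)cc2)C/C(C)=C/CC[C@@H](CO[Si](c2ccccc2)(c2ccccc2)C(C)(C)C)C1
F9 | step 11 | (4R,6R,7R,8R,1(10)E)-8-[(4-methoxybenzyl)oxy]-15-[(tert-butyldiphenylsilyl)oxy]-13-norgermacr-1(10)-en-12,6-olide (trans-fused) | O=C1O[C@@H]2C[C@H](CO[Si](c3ccccc3)(c3ccccc3)C(C)(C)C)CC/C=C(\C)C[C@@H](OCc3ccc(OC)cc3)[C@H]2C1
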